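**Retrosynthetic overview**

1. Feature: in rings B and D the carbon bonded to the ring C oxygen lies between two C–OH carbons and has an oxygen on the para carbon. Each ring is thus a cyclized 3,5-dioxohexanoate whose C6 already carries the ring C oxygen. (Lettering: A/E outer trihydroxyphenoxy rings, B/D the rings they cap, G/H the C-bonded trihydroxyphenyl rings, C the central ring, F the chlorinated ring.)
2. Target ⇐ O-demethylation and O-debenzylation ⇐ rings A and E, which show the same pattern toward the ring B/D oxygens, closed from 6-(aryloxymethyl)-4-benzyloxy-2-pyranones hung on the ring B/D hydroxyls (second use of the key reaction).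
3. Biaryl bonds B–G and D–H ⇐ double Suzuki coupling at bromides placed on the free resorcinol rings B and D.
4. Rings B and D ⇐ two-directional benzyloxide opening and Claisen closure of the bis(pyranonylmethyl) ether of the ring C resorcinol ⇐ Williamson alkylation with 4-benzyloxy-6-(bromomethyl)-2-pyranone; ring C–O–ring F ⇐ Chan–Lam coupling.
5. Ring order: F and C are bought and joined first, B and D are built, G and H are attached, A and E are built last.

Key step: step 7

Remark: the target has no stereocenter and no configuration is drawn for the two crowded biaryl axes, so none is controlled; sodium benzyloxide is taken as the commercial 1 M solution in benzyl alcohol.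

**Route**

Step 1
Reactants: 1 4-hydroxy-6-methyl-2H-pyran-2-one
Product: 2 4-(benzyloxy)-6-methyl-2H-pyran-2-one
Conditions: BnOH, PPh3, DIAD, THF, 0 °C → rt
Reagents that add atoms: benzyl alcohol, OCc1ccccc1
Why: Mitsunobu alkylation of the acidic 4-hydroxyl (a vinylogous acid) with a primary alcohol should go to the 4-oxygen and not to C3 or the lactone carbonyl oxygen.

Step 2
Reactants: 2 4-(benzyloxy)-6-methyl-2H-pyran-2-one
Product: 3 4-(benzyloxy)-6-(bromomethyl)-2H-pyran-2-one
Conditions: NBS, AIBN (cat.), PhCF3, 80 °C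
Reagents that add atoms: N-bromosuccinimide, O=C1CCC(=O)N1Br
Why: Wohl–Ziegler bromination, in which the 6-methyl group gives a radical delocalized through the dienyl lactone as in the 4-methoxy analogue, while the benzylic CH2 sits on an acyloxy-like vinylogous ester oxygen and should react more slowly, as benzyl esters do.

Step 3
Reactants: 4 2-chloro-1,3-dimethoxybenzene
Product: 6 (4-chloro-3,5-dimethoxyphenyl)boronic acid, via aryl pinacol boronate 5 (not isolated)
Conditions: [Ir(OMe)(cod)]2 (cat.), dtbpy, B2pin2, THF, 80 °C; then NaIO4, aq HCl, THF/H2O, rt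
Reagents that add atoms: bis(pinacolato)diboron, CC1(C)OB(OC1(C)C)B1OC(C)(C)C(C)(C)O1; water, O
Why: Iridium-catalysed C–H borylation is sterically controlled and should take the only C–H without an ortho substituent (C5, para to chlorine) with the aryl chloride untouched, and periodate cleavage of the pinacol ester frees the boronic acid needed for the copper coupling.

Step 4
Reactants: 7 2,6-dibromo-4-methoxyphenol; 6 (4-chloro-3,5-dimethoxyphenyl)boronic acid
Product: 8 1,3-dibromo-2-(4-chloro-3,5-dimethoxyphenoxy)-5-methoxybenzene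
Conditions: Cu(OAc)2, pyridine, 4 Å MS, CH2Cl2, O2 (1 atm), rt
Reagents that add atoms: none
Why: Chan–Lam O-arylation runs at room temperature, accepts di-ortho-halogenated phenols and activates neither C–Br nor C–Cl, so the crowded ring C–O–ring F ether should form with all three halogens kept.

Step 5
Reactants: 8 1,3-dibromo-2-(4-chloro-3,5-dimethoxyphenoxy)-5-methoxybenzene
Product: 10 2-(4-chloro-3,5-dimethoxyphenoxy)-5-methoxybenzene-1,3-diol, via bis(pinacol boronate) 9 (not isolated)
Conditions: Pd(dppf)Cl2 (cat.), B2pin2, KOAc, 1,4-dioxane, 90 °C; then 30% H2O2, aq NaOH, THF, 0 °C → rt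
Reagents that add atoms: hydrogen peroxide, OO
Why: Miyaura borylation with Pd(dppf)Cl2 should insert into the two C–Br bonds but not into the electron-rich C–Cl bond flanked by two methoxy groups, and alkaline peroxide oxidation of the arylboronates (aryl shift from boron to oxygen) gives the resorcinol.

Step 6
Reactants: 10 2-(4-chloro-3,5-dimethoxyphenoxy)-5-methoxybenzene-1,3-diol; 3 4-(benzyloxy)-6-(bromomethyl)-2H-pyran-2-one (2 equiv)
Product: 11 1,3-bis[(4-benzyloxy-2-oxo-2H-pyran-6-yl)methoxy]-2-(4-chloro-3,5-dimethoxyphenoxy)-5-methoxybenzene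
Conditions: K2CO3, acetone, 50 °C
Reagents that add atoms: none
Why: Williamson etherification of the two phenoxides with a primary allylic-type bromide, an SN2 reaction established for 6-(bromomethyl)-4-methoxy-2-pyranone and phenols, sets both crowded ring C ethers without any aryl–oxygen coupling.

Step 7
Reactants: 11 1,3-bis[(4-benzyloxy-2-oxo-2H-pyran-6-yl)methoxy]-2-(4-chloro-3,5-dimethoxyphenoxy)-5-methoxybenzene
Product: 13 1,3-bis[4-(benzyloxy)-2,6-dihydroxyphenoxy]-2-(4-chloro-3,5-dimethoxyphenoxy)-5-methoxybenzene, via bis(benzyl keto ester) 12 (not isolated)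
Conditions: BnONa (1 M in BnOH, excess), THF, argon, 0 → 60 °C; then aq HCl
Reagents that add atoms: none
Why: Proposed new method: benzyloxide adds to the lactone carbonyl of each 4-benzyloxy-2-pyranone and opens it to the enolate of a benzyl (E)-3-benzyloxy-5-oxohex-2-enoate (12), whose enol ether double bond, inherited from the ring, holds the ester and the ketone chain on the same side; proton transfer then gives the ketone enolate at the aryloxy-bearing chain C6, which attacks the ester carbonyl, expels benzyloxide and leaves a cyclohexenedione that tautomerizes to the 2-aryloxy-5-benzyloxyresorcinol. The closest known reaction type is the alkoxide opening of 4-oxygenated 6-alkyl-2-pyranones to 3,5-dioxohexanoates and their Claisen cyclization to phloroglucinols; a 6-aryloxymethyl pyranone has not been taken through this sequence. Rings B and D each close by a 6-(enolendo)-exo-trig Claisen condensation, the enolate C6=C5 bond lying inside the new ring, that forms one C–C bond per arm. No stereocenter is created. The step needs alkoxide attack at the lactone carbonyl and C-acylation through chain C6: the aryloxy group acidifies C6, the chain C4 carbanion could only close a four-membered ring, O-acylation merely returns the pyranone, the vinylic chain C2 cannot be deprotonated so the ester stays an electrophile, and exchange of the 4-alkoxy group is invisible because the nucleophile is benzyloxide. Aromatization to the bis(resorcinolate) is irreversible and should drain the reversible equilibria that precede it.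

Step 8
Reactants: 13 1,3-bis[4-(benzyloxy)-2,6-dihydroxyphenoxy]-2-(4-chloro-3,5-dimethoxyphenoxy)-5-methoxybenzene
Product: 14 1,3-bis[4-(benzyloxy)-3-bromo-2,6-dihydroxyphenoxy]-2-(4-chloro-3,5-dimethoxyphenoxy)-5-methoxybenzene
Conditions: NBS (2.0 equiv), CH2Cl2/MeCN, −78 → −20 °C
Reagents that add atoms: N-bromosuccinimide, O=C1CCC(=O)N1Br
Why: Electrophilic aromatic bromination should go to the two free resorcinol rings, far more nucleophilic than the fully etherified rings C and F, at the position ortho and para to the hydroxyls (the two open positions of each ring are equivalent), and the first bromine slows a second one on the same ring.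

Step 9
Reactants: 14 1,3-bis[4-(benzyloxy)-3-bromo-2,6-dihydroxyphenoxy]-2-(4-chloro-3,5-dimethoxyphenoxy)-5-methoxybenzene
Product: 15 1,3-bis[4-(benzyloxy)-3-bromo-2,6-dimethoxyphenoxy]-2-(4-chloro-3,5-dimethoxyphenoxy)-5-methoxybenzene
Conditions: MeI, K2CO3, DMF, rt → 40 °C
Reagents that add atoms: iodomethane, CI
Why: Williamson O-methylation of the four phenols, to which the aryl bromides, the aryl chloride and the benzyl ethers are inert.

Step 10
Reactants: 15 1,3-bis[4-(benzyloxy)-3-bromo-2,6-dimethoxyphenoxy]-2-(4-chloro-3,5-dimethoxyphenoxy)-5-methoxybenzene; 16 (2,4,6-trimethoxyphenyl)boronic acid (2 equiv)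
Product: 17 1,3-bis[4-(benzyloxy)-2,6-dimethoxy-3-(2,4,6-trimethoxyphenyl)phenoxy]-2-(4-chloro-3,5-dimethoxyphenoxy)-5-methoxybenzene
Conditions: Pd(OAc)2, SPhos, K3PO4, toluene/H2O, 80 °C
Reagents that add atoms: none
Why: Suzuki–Miyaura coupling, one boronic acid per C–Br bond, with the dialkylbiarylphosphine SPhos, a ligand suited to tetra-ortho-substituted biaryls and di-ortho-methoxy boronic acids; oxidative addition should prefer the C–Br bonds over the C–Cl bond buried between two methoxy groups, and the boronic acid is charged in portions beyond the two equivalents that the coupling consumes because protodeboronation competes.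

Step 11
Reactants: 17 1,3-bis[4-(benzyloxy)-2,6-dimethoxy-3-(2,4,6-trimethoxyphenyl)phenoxy]-2-(4-chloro-3,5-dimethoxyphenoxy)-5-methoxybenzene
Product: 18 1,3-bis[4-hydroxy-2,6-dimethoxy-3-(2,4,6-trimethoxyphenyl)phenoxy]-2-(4-chloro-3,5-dimethoxyphenoxy)-5-methoxybenzene
Conditions: H2 (1 atm), Pd/C, EtOAc, rt
Reagents that add atoms: none
Why: Hydrogenolysis of the two aryl benzyl ethers in a neutral, base-free medium, where the hindered, electron-rich aryl chloride should be reduced much more slowly than O-benzyl.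

Step 12
Reactants: 18 1,3-bis[4-hydroxy-2,6-dimethoxy-3-(2,4,6-trimethoxyphenyl)phenoxy]-2-(4-chloro-3,5-dimethoxyphenoxy)-5-methoxybenzene; 3 4-(benzyloxy)-6-(bromomethyl)-2H-pyran-2-one (2 equiv)
Product: 19 1,3-bis{4-[(4-benzyloxy-2-oxo-2H-pyran-6-yl)methoxy]-2,6-dimethoxy-3-(2,4,6-trimethoxyphenyl)phenoxy}-2-(4-chloro-3,5-dimethoxyphenoxy)-5-methoxybenzene
Conditions: K2CO3, DMF, rt → 40 °C
Reagents that add atoms: none
Why: Williamson etherification as in step 6; the phenoxide next to the twisted trimethoxyphenyl ring remains open to a primary allylic-type bromide, so the crowded ring A/E ethers also enter as alkyl ethers.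

Step 13
Reactants: 19 1,3-bis{4-[(4-benzyloxy-2-oxo-2H-pyran-6-yl)methoxy]-2,6-dimethoxy-3-(2,4,6-trimethoxyphenyl)phenoxy}-2-(4-chloro-3,5-dimethoxyphenoxy)-5-methoxybenzene
Product: 21 1,3-bis{4-[4-(benzyloxy)-2,6-dihydroxyphenoxy]-2,6-dimethoxy-3-(2,4,6-trimethoxyphenyl)phenoxy}-2-(4-chloro-3,5-dimethoxyphenoxy)-5-methoxybenzene, via bis(benzyl keto ester) 20 (not isolated)
Conditions: BnONa (1 M in BnOH, excess), THF, argon, 0 → 60 °C; then aq HCl
Reagents that add atoms: none
Why: Proposed new method: the same benzyloxide opening of the lactone, 6-(enolendo)-exo-trig Claisen closure by the aryloxy-bearing carbanion and aromatization as in step 7, here closing rings A and E on an aryloxymethylpyranone that differs only in the remote aryl group; the closest known reaction type is the alkoxide opening of 4-oxygenated 6-alkyl-2-pyranones and Claisen cyclization of the 3,5-dioxohexanoate to a phloroglucinol, and the methyl ethers, diaryl ethers and aryl chloride are inert to alkoxide.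

Step 14
Reactants: 21 1,3-bis{4-[4-(benzyloxy)-2,6-dihydroxyphenoxy]-2,6-dimethoxy-3-(2,4,6-trimethoxyphenyl)phenoxy}-2-(4-chloro-3,5-dimethoxyphenoxy)-5-methoxybenzene
Product: 22 1,3-bis[2,6-dimethoxy-4-(2,4,6-trihydroxyphenoxy)-3-(2,4,6-trimethoxyphenyl)phenoxy]-2-(4-chloro-3,5-dimethoxyphenoxy)-5-methoxybenzene
Conditions: H2 (1 atm), Pd/C, EtOAc/MeOH, rt
Reagents that add atoms: none
Why: Hydrogenolysis as in step 11 removes the last benzyl ethers before the Lewis acid step, so that no benzyl cation is formed next to phloroglucinol-type rings.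

Step 15
Reactants: 22 1,3-bis[2,6-dimethoxy-4-(2,4,6-trihydroxyphenoxy)-3-(2,4,6-trimethoxyphenyl)phenoxy]-2-(4-chloro-3,5-dimethoxyphenoxy)-5-methoxybenzene
Product: 23 3,5-bis[2,6-dihydroxy-4-(2,4,6-trihydroxyphenoxy)-3-(2,4,6-trihydroxyphenyl)phenoxy]-4-(4-chloro-3,5-dihydroxyphenoxy)phenol (CNP0275555.0)
Conditions: BBr3 (large excess), CH2Cl2, −78 °C → rt; then MeOH, H2O
Reagents that add atoms: none
Why: BBr3 should cleave all thirteen aryl methyl ethers by O–B complexation and bromide attack at methyl, while the diaryl ethers, the biaryl bonds and the aryl chloride are stable.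

**Compound list**

1 | 4-hydroxy-6-methyl-2H-pyran-2-one | CC1=CC(O)=CC(=O)O1 | starting material
2 | 4-(benzyloxy)-6-methyl-2H-pyran-2-one | CC1=CC(OCc2ccccc2)=CC(=O)O1 | intermediate
3 | 4-(benzyloxy)-6-(bromomethyl)-2H-pyran-2-one | BrCC1=CC(OCc2ccccc2)=CC(=O)O1 | intermediate
4 | 2-chloro-1,3-dimethoxybenzene | COc1cccc(OC)c1Cl | starting material
5 | 2-(4-chloro-3,5-dimethoxyphenyl)-4,4,5,5-tetramethyl-1,3,2-dioxaborolane | COc1cc(B2OC(C)(C)C(C)(C)O2)cc(OC)c1Cl | intermediate
6 | (4-chloro-3,5-dimethoxyphenyl)boronic acid | COc1cc(B(O)O)cc(OC)c1Cl | intermediate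
7 | 2,6-dibromo-4-methoxyphenol | COc1cc(Br)c(O)c(Br)c1 | starting material
8 | 1,3-dibromo-2-(4-chloro-3,5-dimethoxyphenoxy)-5-methoxybenzene | COc1cc(Br)c(Oc2cc(OC)c(Cl)c(OC)c2)c(Br)c1 | intermediate
9 | 2,2'-[2-(4-chloro-3,5-dimethoxyphenoxy)-5-methoxy-1,3-phenylene]bis(4,4,5,5-tetramethyl-1,3,2-dioxaborolane) | COc1cc(B2OC(C)(C)C(C)(C)O2)c(Oc2cc(OC)c(Cl)c(OC)c2)c(B2OC(C)(C)C(C)(C)O2)c1 | intermediate
10 | 2-(4-chloro-3,5-dimethoxyphenoxy)-5-methoxybenzene-1,3-diol | COc1cc(O)c(Oc2cc(OC)c(Cl)c(OC)c2)c(O)c1 | intermediate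
11 | 1,3-bis[(4-benzyloxy-2-oxo-2H-pyran-6-yl)methoxy]-2-(4-chloro-3,5-dimethoxyphenoxy)-5-methoxybenzene | COc1cc(OCC2=CC(OCc3ccccc3)=CC(=O)O2)c(Oc2cc(OC)c(Cl)c(OC)c2)c(OCC2=CC(OCc3ccccc3)=CC(=O)O2)c1 | intermediate
12 | ring-opened form of 11: 1,3-bis{[(4E)-4,6-bis(benzyloxy)-2,6-dioxohex-4-en-1-yl]oxy}-2-(4-chloro-3,5-dimethoxyphenoxy)-5-methoxybenzene (each arm a benzyl (2E)-3-benzyloxy-5-oxohex-2-enoate bonded through C6 to a ring C oxygen) | COc1cc(OCC(=O)C/C(OCc2ccccc2)=C\C(=O)OCc2ccccc2)c(Oc2cc(OC)c(Cl)c(OC)c2)c(OCC(=O)C/C(OCc2ccccc2)=C\C(=O)OCc2ccccc2)c1 | intermediate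
13 | 1,3-bis[4-(benzyloxy)-2,6-dihydroxyphenoxy]-2-(4-chloro-3,5-dimethoxyphenoxy)-5-methoxybenzene | COc1cc(Oc2c(O)cc(OCc3ccccc3)cc2O)c(Oc2cc(OC)c(Cl)c(OC)c2)c(Oc2c(O)cc(OCc3ccccc3)cc2O)c1 | intermediate
14 | 1,3-bis[4-(benzyloxy)-3-bromo-2,6-dihydroxyphenoxy]-2-(4-chloro-3,5-dimethoxyphenoxy)-5-methoxybenzene | COc1cc(Oc2c(O)cc(OCc3ccccc3)c(Br)c2O)c(Oc2cc(OC)c(Cl)c(OC)c2)c(Oc2c(O)cc(OCc3ccccc3)c(Br)c2O)c1 | intermediate
15 | 1,3-bis[4-(benzyloxy)-3-bromo-2,6-dimethoxyphenoxy]-2-(4-chloro-3,5-dimethoxyphenoxy)-5-methoxybenzene | COc1cc(Oc2c(OC)cc(OCc3ccccc3)c(Br)c2OC)c(Oc2cc(OC)c(Cl)c(OC)c2)c(Oc2c(OC)cc(OCc3ccccc3)c(Br)c2OC)c1 | intermediate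
16 | (2,4,6-trimethoxyphenyl)boronic acid | COc1cc(OC)c(B(O)O)c(OC)c1 | starting material
17 | 1,3-bis[4-(benzyloxy)-2,6-dimethoxy-3-(2,4,6-trimethoxyphenyl)phenoxy]-2-(4-chloro-3,5-dimethoxyphenoxy)-5-methoxybenzene | COc1cc(Oc2c(OC)cc(OCc3ccccc3)c(-c3c(OC)cc(OC)cc3OC)c2OC)c(Oc2cc(OC)c(Cl)c(OC)c2)c(Oc2c(OC)cc(OCc3ccccc3)c(-c3c(OC)cc(OC)cc3OC)c2OC)c1 | intermediate
18 | 1,3-bis[4-hydroxy-2,6-dimethoxy-3-(2,4,6-trimethoxyphenyl)phenoxy]-2-(4-chloro-3,5-dimethoxyphenoxy)-5-methoxybenzene | COc1cc(Oc2c(OC)cc(O)c(-c3c(OC)cc(OC)cc3OC)c2OC)c(Oc2cc(OC)c(Cl)c(OC)c2)c(Oc2c(OC)cc(O)c(-c3c(OC)cc(OC)cc3OC)c2OC)c1 | intermediate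
19 | 1,3-bis{4-[(4-benzyloxy-2-oxo-2H-pyran-6-yl)methoxy]-2,6-dimethoxy-3-(2,4,6-trimethoxyphenyl)phenoxy}-2-(4-chloro-3,5-dimethoxyphenoxy)-5-methoxybenzene | COc1cc(Oc2c(OC)cc(OCC3=CC(OCc4ccccc4)=CC(=O)O3)c(-c3c(OC)cc(OC)cc3OC)c2OC)c(Oc2cc(OC)c(Cl)c(OC)c2)c(Oc2c(OC)cc(OCC3=CC(OCc4ccccc4)=CC(=O)O3)c(-c3c(OC)cc(OC)cc3OC)c2OC)c1 | intermediate
20 | ring-opened form of 19: each pyranone opened to a benzyl (2E)-3-benzyloxy-5-oxohex-2-enoate bonded through C6 to the ring B (ring D) oxygen | COc1cc(Oc2c(OC)cc(OCC(=O)C/C(OCc3ccccc3)=C\C(=O)OCc3ccccc3)c(-c3c(OC)cc(OC)cc3OC)c2OC)c(Oc2cc(OC)c(Cl)c(OC)c2)c(Oc2c(OC)cc(OCC(=O)C/C(OCc3ccccc3)=C\C(=O)OCc3ccccc3)c(-c3c(OC)cc(OC)cc3OC)c2OC)c1 | intermediate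
21 | 1,3-bis{4-[4-(benzyloxy)-2,6-dihydroxyphenoxy]-2,6-dimethoxy-3-(2,4,6-trimethoxyphenyl)phenoxy}-2-(4-chloro-3,5-dimethoxyphenoxy)-5-methoxybenzene | COc1cc(Oc2c(OC)cc(Oc3c(O)cc(OCc4ccccc4)cc3O)c(-c3c(OC)cc(OC)cc3OC)c2OC)c(Oc2cc(OC)c(Cl)c(OC)c2)c(Oc2c(OC)cc(Oc3c(O)cc(OCc4ccccc4)cc3O)c(-c3c(OC)cc(OC)cc3OC)c2OC)c1 | intermediate
22 | 1,3-bis[2,6-dimethoxy-4-(2,4,6-trihydroxyphenoxy)-3-(2,4,6-trimethoxyphenyl)phenoxy]-2-(4-chloro-3,5-dimethoxyphenoxy)-5-methoxybenzene | COc1cc(Oc2c(OC)cc(Oc3c(O)cc(O)cc3O)c(-c3c(OC)cc(OC)cc3OC)c2OC)c(Oc2cc(OC)c(Cl)c(OC)c2)c(Oc2c(OC)cc(Oc3c(O)cc(O)cc3O)c(-c3c(OC)cc(OC)cc3OC)c2OC)c1 | intermediate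
23 | 3,5-bis[2,6-dihydroxy-4-(2,4,6-trihydroxyphenoxy)-3-(2,4,6-trihydroxyphenyl)phenoxy]-4-(4-chloro-3,5-dihydroxyphenoxy)phenol | Oc1cc(O)c(Oc2cc(O)c(Oc3cc(O)cc(Oc4c(O)cc(Oc5c(O)cc(O)cc5O)c(-c5c(O)cc(O)cc5O)c4O)c3Oc3cc(O)c(Cl)c(O)c3)c(O)c2-c2c(O)cc(O)cc2O)c(O)c1 | target

**Step count and risk**

Total step count: 15. Longest linear sequence: 13 steps (steps 3 to 15, from 4).

Steps most likely to fail:

1. Step 7 (proposed new method). The reversible ring opening may only return the pyranone, or the extended enolate conjugated to the enoate may persist as an unreactive resting state. Alkoxide cleavage of the keto ester could also fragment the arms before C-acylation takes place in both of them. The fallback uses known chemistry, sets out from 8 and comes back to the route at 15. Commercial 2,6-dimethoxybenzene-1,4-diol would be benzylated at its unhindered hydroxyl (BnBr, K2CO3, acetone) to 4-(benzyloxy)-2,6-dimethoxyphenol F1. A double Ullmann diaryl ether coupling of F1 with 8 (CuI, picolinic acid, K3PO4, DMSO, 110 °C) would give 1,3-bis[4-(benzyloxy)-2,6-dimethoxyphenoxy]-2-(4-chloro-3,5-dimethoxyphenoxy)-5-methoxybenzene F2. NBS (2 equiv, MeCN, 0 °C) would then brominate each trialkoxy ring between OBn and OMe, the most activated position of the molecule, to give 15.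

2. Step 13 (proposed new method). The same processes as in step 7 may intervene, now with a substrate that is costly to remake, and incomplete closure of the second arm would leave mixed products. The fallback uses known chemistry, sets out from 18 and comes back at 23. A double Ullmann coupling of 18 with commercial 2-iodo-1,3,5-trimethoxybenzene (CuI, picolinic acid, K3PO4, DMSO, 110 °C) would give 1,3-bis[2,6-dimethoxy-4-(2,4,6-trimethoxyphenoxy)-3-(2,4,6-trimethoxyphenyl)phenoxy]-2-(4-chloro-3,5-dimethoxyphenoxy)-5-methoxybenzene F3. BBr3 (CH2Cl2, −78 °C → rt) would then cleave its nineteen methyl ethers to 23.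

3. Step 10. Protodeboronation of the di-ortho-methoxy boronic acid may outrun transmetalation at the di-ortho-substituted palladium centre. The coupling may also stall after one arm, or slow insertion into the C–Cl bond of ring F may erode chemoselectivity. The fallback sets out from 15 and comes back at 17. 1,3,5-Trimethoxybenzene would be lithiated (n-BuLi, THF, 0 °C) to (2,4,6-trimethoxyphenyl)lithium F4 and transmetalated with ZnCl2 to (2,4,6-trimethoxyphenyl)zinc chloride F5. A Negishi coupling of F5 with 15 (Pd2(dba)3, RuPhos, THF, 65 °C), which has no protodemetalation channel under anhydrous conditions, would give 17.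

**Further compounds**

F1 | step 7 | 4-(benzyloxy)-2,6-dimethoxyphenol | COc1cc(OCc2ccccc2)cc(OC)c1O
F2 | step 7 | 1,3-bis[4-(benzyloxy)-2,6-dimethoxyphenoxy]-2-(4-chloro-3,5-dimethoxyphenoxy)-5-methoxybenzene | COc1cc(Oc2c(OC)cc(OCc3ccccc3)cc2OC)c(Oc2cc(OC)c(Cl)c(OC)c2)c(Oc2c(OC)cc(OCc3ccccc3)cc2OC)c1
F3 | step 13 | 1,3-bis[2,6-dimethoxy-4-(2,4,6-trimethoxyphenoxy)-3-(2,4,6-trimethoxyphenyl)phenoxy]-2-(4-chloro-3,5-dimethoxyphenoxy)-5-methoxybenzene | COc1cc(Oc2c(OC)cc(Oc3c(OC)cc(OC)cc3OC)c(-c3c(OC)cc(OC)cc3OC)c2OC)c(Oc2cc(OC)c(Cl)c(OC)c2)c(Oc2c(OC)cc(Oc3c(OC)cc(OC)cc3OC)c(-c3c(OC)cc(OC)cc3OC)c2OC)c1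
F4 | step 10 | (2,4,6-trimethoxyphenyl)lithium | [Li]c1c(OC)cc(OC)cc1OC
F5 | step 10 | (2,4,6-trimethoxyphenyl)zinc chloride | COc1cc(OC)c([Zn]Cl)c(OC)c1
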